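**Plan**
Ring numbering of the target: C1 bears the side chain, C2 is CMe2, C3 and C5 carry Br, C6 is the methylidene carbon. Retrosynthetic cuts, in order: C5–Br, C3–Br (each from an alcohol with inversion), the ring bond C1–C6, the aldol bond C3–C4, one methyl on C2, the Wittig bond C1–C2; what remains is (S)-linalool.
Enabling feature: the exocyclic C6=CH2 lies directly beside the tertiary C1–H, so the ring is a 2-alkyl-1-methylidenecyclohexane. That is the product pattern of a reductive (hydrometalative) closure of a 1,7-enyne: terminal alkyne carbon → =CH2, internal alkyne carbon → C6, proximal alkene carbon → C1.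
Forward: linalool → C6 aldehyde → α,α-dimethyl β,γ-unsaturated aldehyde → ynone aldol → syn-1,3-diol enyne → the single ring, closed at C1–C6 → bromide at C3 → bromide at C5.
Stereochemistry: the side-chain carbinol is that of (S)-linalool; C3–O is set by a ligand-controlled aldol. A helper C5–OH of temporary (equatorial) configuration, from syn reduction, fixes the chair so that C1 forms cis to both oxygens. C3–OH is inverted to the axial bromide; the helper is oxidized out and the ketone re-reduced opposite the axial bromine before the last inversion at C5.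

Key step: step 10

Assumption: (S)-(+)-linalool of high enantiomeric purity is taken as the commercial source of the side-chain carbinol.

Step 1
Reactants: 1 (S)-(+)-linalool [(3S)-3,7-dimethylocta-1,6-dien-3-ol]
Product: 2 (3S)-3,7-dimethyl-3-(triethylsilyloxy)octa-1,6-diene
Conditions: Et3SiOTf, 2,6-lutidine, CH2Cl2, −78 → 0 °C
Reagents that add atoms: triethylsilyl trifluoromethanesulfonate, CC[Si](CC)(CC)OS(=O)(=O)C(F)(F)F
Why: O-Silylation (silyl ether protection) of the hindered tertiary allylic alcohol with the silyl triflate masks the carbinol for the enolate and hydride steps without touching its configuration.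

Step 2
Reactants: 2
Product: 4 (4S)-4-methyl-4-(triethylsilyloxy)hex-5-enal, via secondary ozonide 3 (not isolated)
Conditions: O3 (1 equiv), CH2Cl2, −78 °C; then Me2S, −78 °C → rt
Reagents that add atoms: ozone, [O-][O+]=O
Why: Ozonolysis with one equivalent of the electrophilic oxidant should cleave the electron-rich trisubstituted alkene much faster than the hindered vinyl group on the oxygenated quaternary carbon, and reduction of the ozonide gives the aldehyde.

Step 3
Reactants: 4; 5 ethyl 2-(triphenylphosphoranylidene)propanoate
Product: 6 ethyl (2E,6S)-2,6-dimethyl-6-(triethylsilyloxy)octa-2,7-dienoate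
Conditions: toluene, 60 °C
Reagents that add atoms: none
Why: Wittig olefination with the stabilized α-methyl ylide should give the (E)-trisubstituted enoate and joins the future C1 and C2.

Step 4
Reactants: 6
Product: 8 ethyl (3E,6S)-2,2,6-trimethyl-6-(triethylsilyloxy)octa-3,7-dienoate, via lithium dienolate 7 (not isolated)
Conditions: LiN(i-Pr)2, HMPA, THF, −78 °C; then MeI, −78 → 0 °C
Reagents that add atoms: iodomethane, CI
Why: Deconjugative α-alkylation: γ-deprotonation gives the extended dienolate, which is methylated at the α-carbon to build the gem-dimethyl quaternary carbon and move the alkene to the β,γ-position, where E geometry is expected because allylic strain with the α-methyl keeps the chain away from the fully substituted carbon.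

Step 5
Reactants: 8
Product: 9 (3E,6S)-2,2,6-trimethyl-6-(triethylsilyloxy)octa-3,7-dienal
Conditions: i-Bu2AlH (1.1 equiv), CH2Cl2, −78 °C; aq. potassium sodium tartrate
Reagents that add atoms: none
Why: Partial hydride reduction of the hindered α,α-disubstituted ester should stop at the tetrahedral aluminate at low temperature and release the non-enolizable aldehyde on work-up.

Step 6
Reactants: 9; 10 4-(trimethylsilyl)but-3-yn-2-one
Product: 11 (5S,7E,10S)-5-hydroxy-6,6,10-trimethyl-10-(triethylsilyloxy)-1-(trimethylsilyl)dodeca-7,11-dien-1-yn-3-one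
Conditions: ProPhenol (10 mol %, the antipode that gives the 5S aldol, chosen by trial), Et2Zn (20 mol %), 4 Å molecular sieves, THF, 0 °C
Reagents that add atoms: none
Why: Direct catalytic asymmetric aldol addition: the dinuclear zinc–ProPhenol complex forms the zinc enolate of the methyl ynone and delivers it to one face of the non-enolizable α-quaternary aldehyde, so the new carbinol center (5S, to be confirmed by Mosher ester analysis) is set by the ligand and not by the remote silyloxy center.

Step 7
Reactants: 11
Product: 13 (3R,5S,7E,10S)-6,6,10-trimethyl-10-(triethylsilyloxy)-1-(trimethylsilyl)dodeca-7,11-dien-1-yne-3,5-diol, via diethylboron chelate 12 (not isolated)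
Conditions: Et2BOMe, THF/MeOH (4:1), −78 °C; then NaBH4, −78 °C; evaporation from MeOH
Reagents that add atoms: none
Why: Narasaka–Prasad reduction: external hydride adds to the six-membered diethylboron chelate of the β-hydroxy ynone from the face that gives the syn-1,3-diol, which sets the propargylic center (3R) from the 5S carbinol.

Step 8
Reactants: 13
Product: 14 (3R,5S,7E,10S)-6,6,10-trimethyl-10-(triethylsilyloxy)dodeca-7,11-dien-1-yne-3,5-diol
Conditions: K2CO3 (cat.), MeOH, 0 °C → rt
Reagents that add atoms: none
Why: Protodesilylation of the silylalkyne by methanolysis frees the terminal alkyne while the hindered tertiary silyl ether survives.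

Step 9
Reactants: 14
Product: 15 (3R,5S,7E,10S)-3-(tert-butyldimethylsilyloxy)-6,6,10-trimethyl-10-(triethylsilyloxy)dodeca-7,11-dien-1-yn-5-ol
Conditions: t-BuMe2SiCl (1.05 equiv), imidazole, DMF, 0 °C
Reagents that add atoms: tert-butyl(chloro)dimethylsilane, CC(C)(C)[Si](C)(C)Cl
Why: Selective O-silylation protects the unhindered propargylic hydroxyl and leaves free the neopentyl hydroxyl that is flanked by the quaternary carbon.

Step 10
Reactants: 15
Product: 16 (1S,3S,5R)-5-(tert-butyldimethylsilyloxy)-2,2-dimethyl-4-methylidene-3-[(3S)-3-methyl-3-(triethylsilyloxy)pent-4-en-1-yl]cyclohexan-1-ol (hydroxyl, side chain, silyloxy group all cis)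
Conditions: Pd2(dba)3·CHCl3 (5 mol %), P(o-tol)3 (20 mol %), AcOH (2 equiv), Et3SiH (5 equiv), THF, rt → 45 °C
Reagents that add atoms: none
Why: Acetic acid adds oxidatively to zerovalent palladium to give a palladium hydride (divalent palladium) that hydropalladates the terminal alkyne with the metal on the internal carbon; this alkenylpalladium inserts the (E)-alkene by syn-carbopalladation, forming the ring bond C1–C6 (target numbering), and the secondary alkylpalladium on the side-chain carbon is intercepted by Et3SiH and gives C–H by reductive elimination. The closest known reaction type is the palladium-hydride reductive cyclization (cycloreduction) of 1,6- and 1,7-enynes with a silane and a carboxylic acid. The six-membered ring closes in the 6-exo-trig mode with respect to the alkene, the former internal alkyne carbon becoming ring carbon C6 and the terminal one the exocyclic CH2. The new stereocenter C1 is controlled by a chair-like insertion transition state: the syn-1,3 relation of the hydroxyl and silyloxy groups excludes the chair in which both are axial (the silyl ether oxygen is too poor a hydrogen-bond acceptor to rescue it), so both sit equatorial and the alkene adds with its chain pseudo-equatorial, cis to both oxygens. The step needs hydride capture to outrun β-hydride elimination (which would give dienes) and the alkyne to react before either alkene; excess silane is meant to secure the first, while the preference of the palladium hydride for the terminal alkyne, the gem-dimethyl (Thorpe–Ingold) compression of the tether and the inertness of the remote vinyl group on the fully substituted carbinol carbon are meant to secure the second.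

Step 11
Reactants: 16
Product: 17 tert-butyl({(1R,3R,5R)-5-bromo-4,4-dimethyl-2-methylidene-3-[(3S)-3-methyl-3-(triethylsilyloxy)pent-4-en-1-yl]cyclohexyl}oxy)dimethylsilane (silyloxy group and side chain cis, bromine trans to both)
Conditions: CBr4, PPh3, 2,6-lutidine, toluene, 0 → 60 °C
Reagents that add atoms: tetrabromomethane, BrC(Br)(Br)Br
Why: Appel reaction: the equatorial neopentyl alkoxyphosphonium at C3 has no antiperiplanar hydrogen for E2 and is approached by bromide along the axial direction, which in this all-cis series carries only hydrogens, so SN2 inversion should give the axial bromide trans to the side chain, a deoxybromination that has precedent on 2,2-dimethylcyclohexanols.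

Step 12
Reactants: 17
Product: 18 (1R,3R,5R)-5-bromo-3-[(3S)-3-hydroxy-3-methylpent-4-en-1-yl]-4,4-dimethyl-2-methylidenecyclohexan-1-ol
Conditions: HF·pyridine, pyridine, THF, 0 °C → rt
Reagents that add atoms: none
Why: Fluoride-mediated desilylation under non-basic conditions removes both silyl ethers without E2 loss of the axial secondary bromide.

Step 13
Reactants: 18
Product: 19 (3R,5R)-5-bromo-3-[(3S)-3-hydroxy-3-methylpent-4-en-1-yl]-4,4-dimethyl-2-methylidenecyclohexan-1-one
Conditions: MnO2 (activated, excess), CH2Cl2, rt; crude product used at once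
Reagents that add atoms: none
Why: Allylic alcohol oxidation with MnO2 is chemoselective for the secondary allylic hydroxyl (its axial C–H is aligned with the exocyclic π bond), leaves the tertiary alcohol and the bromide alone, and removes the helper carbinol center at C5.

Step 14
Reactants: 19
Product: 20 (1S,3R,5R)-5-bromo-3-[(3S)-3-hydroxy-3-methylpent-4-en-1-yl]-4,4-dimethyl-2-methylidenecyclohexan-1-ol (hydroxyl cis to bromine, trans to the side chain)
Conditions: i-Bu2AlH (2.5 equiv), CH2Cl2, −78 °C
Reagents that add atoms: none
Why: Substrate-controlled 1,2-reduction of the enone: in the chair with equatorial side chain the bromine is axial and shields the face of axial attack, so the bulky hydride should enter from the opposite side and give the axial alcohol cis to bromine and trans to the side chain.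

Step 15
Reactants: 20
Product: 21 (3S)-5-[(1S,3R,5R)-3,5-dibromo-2,2-dimethyl-6-methylidenecyclohexyl]-3-methylpent-1-en-3-ol
Conditions: CBr4, PPh3, 2,6-lutidine, CH2Cl2, −40 → 0 °C
Reagents that add atoms: tetrabromomethane, BrC(Br)(Br)Br
Why: Appel reaction: at low temperature the reagent should activate only the secondary allylic hydroxyl (the hindered tertiary carbinol reacts far more slowly) and bromide should displace it by SN2 inversion, giving the equatorial C5 bromide cis to the side chain, whose C–Br bond is orthogonal to the exocyclic π bond and so is not prone to later allylic transposition.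

**Compound list**
1 | (S)-(+)-linalool | C=C[C@@](C)(O)CCC=C(C)C | starting material
2 | (3S)-3,7-dimethyl-3-(triethylsilyloxy)octa-1,6-diene | C=C[C@@](C)(O[Si](CC)(CC)CC)CCC=C(C)C | intermediate
3 | secondary ozonide of 2 (3,3-dimethyl-1,2,4-trioxolane bearing the side chain at C5; both epimers at that carbon) | C=C[C@@](C)(O[Si](CC)(CC)CC)CCC1OOC(C)(C)O1 | intermediate
4 | (4S)-4-methyl-4-(triethylsilyloxy)hex-5-enal | C=C[C@@](C)(O[Si](CC)(CC)CC)CCC=O | intermediate
5 | ethyl 2-(triphenylphosphoranylidene)propanoate | CCOC(=O)C(C)=P(c1ccccc1)(c1ccccc1)c1ccccc1 | starting material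
6 | ethyl (2E,6S)-2,6-dimethyl-6-(triethylsilyloxy)octa-2,7-dienoate | C=C[C@@](C)(O[Si](CC)(CC)CC)CC/C=C(\C)C(=O)OCC | intermediate
7 | lithium dienolate of 6 (enolate geometry not specified) | C=C[C@@](C)(O[Si](CC)(CC)CC)C/C=C/C(C)=C(O[Li])OCC | intermediate
8 | ethyl (3E,6S)-2,2,6-trimethyl-6-(triethylsilyloxy)octa-3,7-dienoate | C=C[C@@](C)(O[Si](CC)(CC)CC)C/C=C/C(C)(C)C(=O)OCC | intermediate
9 | (3E,6S)-2,2,6-trimethyl-6-(triethylsilyloxy)octa-3,7-dienal | C=C[C@@](C)(O[Si](CC)(CC)CC)C/C=C/C(C)(C)C=O | intermediate
10 | 4-(trimethylsilyl)but-3-yn-2-one | CC(=O)C#C[Si](C)(C)C | starting material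
11 | (5S,7E,10S)-5-hydroxy-6,6,10-trimethyl-10-(triethylsilyloxy)-1-(trimethylsilyl)dodeca-7,11-dien-1-yn-3-one | C=C[C@@](C)(O[Si](CC)(CC)CC)C/C=C/C(C)(C)[C@@H](O)CC(=O)C#C[Si](C)(C)C | intermediate
12 | O-diethylboryl chelate of 11 | C=C[C@@](C)(O[Si](CC)(CC)CC)C/C=C/C(C)(C)[C@@H](OB(CC)CC)CC(=O)C#C[Si](C)(C)C | intermediate
13 | (3R,5S,7E,10S)-6,6,10-trimethyl-10-(triethylsilyloxy)-1-(trimethylsilyl)dodeca-7,11-dien-1-yne-3,5-diol (syn diol) | C=C[C@@](C)(O[Si](CC)(CC)CC)C/C=C/C(C)(C)[C@@H](O)C[C@@H](O)C#C[Si](C)(C)C | intermediate
14 | (3R,5S,7E,10S)-6,6,10-trimethyl-10-(triethylsilyloxy)dodeca-7,11-dien-1-yne-3,5-diol | C=C[C@@](C)(O[Si](CC)(CC)CC)C/C=C/C(C)(C)[C@@H](O)C[C@@H](O)C#C | intermediate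
15 | (3R,5S,7E,10S)-3-(tert-butyldimethylsilyloxy)-6,6,10-trimethyl-10-(triethylsilyloxy)dodeca-7,11-dien-1-yn-5-ol | C=C[C@@](C)(O[Si](CC)(CC)CC)C/C=C/C(C)(C)[C@@H](O)C[C@@H](O[Si](C)(C)C(C)(C)C)C#C | intermediate
16 | (1S,3S,5R)-5-(tert-butyldimethylsilyloxy)-2,2-dimethyl-4-methylidene-3-[(3S)-3-methyl-3-(triethylsilyloxy)pent-4-en-1-yl]cyclohexan-1-ol | C=C[C@@](C)(O[Si](CC)(CC)CC)CC[C@@H]1C(=C)[C@H](O[Si](C)(C)C(C)(C)C)C[C@H](O)C1(C)C | intermediate
17 | tert-butyl({(1R,3R,5R)-5-bromo-4,4-dimethyl-2-methylidene-3-[(3S)-3-methyl-3-(triethylsilyloxy)pent-4-en-1-yl]cyclohexyl}oxy)dimethylsilane | C=C[C@@](C)(O[Si](CC)(CC)CC)CC[C@@H]1C(=C)[C@H](O[Si](C)(C)C(C)(C)C)C[C@@H](Br)C1(C)C | intermediate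
18 | (1R,3R,5R)-5-bromo-3-[(3S)-3-hydroxy-3-methylpent-4-en-1-yl]-4,4-dimethyl-2-methylidenecyclohexan-1-ol | C=C[C@@](C)(O)CC[C@@H]1C(=C)[C@H](O)C[C@@H](Br)C1(C)C | intermediate
19 | (3R,5R)-5-bromo-3-[(3S)-3-hydroxy-3-methylpent-4-en-1-yl]-4,4-dimethyl-2-methylidenecyclohexan-1-one | C=C[C@@](C)(O)CC[C@@H]1C(=C)C(=O)C[C@@H](Br)C1(C)C | intermediate
20 | (1S,3R,5R)-5-bromo-3-[(3S)-3-hydroxy-3-methylpent-4-en-1-yl]-4,4-dimethyl-2-methylidenecyclohexan-1-ol | C=C[C@@](C)(O)CC[C@@H]1C(=C)[C@@H](O)C[C@@H](Br)C1(C)C | intermediate
21 | (3S)-5-[(1S,3R,5R)-3,5-dibromo-2,2-dimethyl-6-methylidenecyclohexyl]-3-methylpent-1-en-3-ol | C=C[C@@](C)(O)CC[C@@H]1C(=C)[C@H](Br)C[C@@H](Br)C1(C)C | target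

**Step count and risks**
Total steps: 15. Longest linear sequence: 15 steps, from 1.

Step 11 is the most likely to fail. Displacement at the neopentyl carbinol carbon may be slower than migration of an antiperiplanar ring bond (ring contraction) or than attack of the phosphonium reagent on the silyl ethers.

Step 15 is second. Bromide may attack the methylidene carbon instead (allylic transposition to the primary bromide with an endocyclic alkene), or the tertiary allylic alcohol may be activated in competition. The fallback replaces phosphonium activation by sulfonate activation followed by halide displacement. From 20, MsCl and Et3N (CH2Cl2, −40 °C) should sulfonylate only the secondary hydroxyl to give the allylic mesylate F1. LiBr in THF at −20 °C then displaces it directly and the route is rejoined at 21.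

Step 10 is third. The alkylpalladium intermediate may undergo β-hydride elimination to dienes before hydride capture, insertion into the hindered alkene may be slow, or facial selectivity at C1 may be poor. The fallback is a radical ring closure. From 15, slow addition of n-Bu3SnH with AIBN (benzene, 80 °C) adds a stannyl radical to the alkyne terminus. The vinyl radical closes 6-exo onto the alkene through the same chair and the side-chain radical is reduced, giving the vinylstannane F2 (E isomer drawn; either alkene isomer serves). Protodestannylation on silica gel in CH2Cl2 rejoins the route at 16.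

**Further compounds**
F1 | step 15 | (1S,3R,5R)-5-bromo-3-[(3S)-3-hydroxy-3-methylpent-4-en-1-yl]-4,4-dimethyl-2-methylidenecyclohexyl methanesulfonate | C=C[C@@](C)(O)CC[C@@H]1C(=C)[C@@H](OS(C)(=O)=O)C[C@@H](Br)C1(C)C
F2 | step 10 | (1S,3S,4E,5R)-5-(tert-butyldimethylsilyloxy)-2,2-dimethyl-3-[(3S)-3-methyl-3-(triethylsilyloxy)pent-4-en-1-yl]-4-[(tributylstannyl)methylidene]cyclohexan-1-ol | C=C[C@@](C)(O[Si](CC)(CC)CC)CC[C@@H]1/C(=C\[Sn](CCCC)(CCCC)CCCC)[C@H](O[Si](C)(C)C(C)(C)C)C[C@H](O)C1(C)C
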